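(All runs come from a simulation for substances that don't exist; noise was put on by code.)

With time the west flask's free substrate stands level, at 44.5% at 4.00 min and 44.4% at 10.0 min, yet its target sinks from 47.9% to 39.8%. Substrate that has reacted is therefore leaving target for something unread.

the same everywhere: substrate 0.050 M
- west: coupling partner 0.055 M; the very flask that is asked about, followed so far
- north-west: coupling partner 0.083 M; run made earlier
- flask: coupling partner 0.0550 M; time 15 min
- west (time / min: target / %, substrate / %): 0.667: 24.0, 72.5; 1.50: 38.5, 56.3; 4.00: 47.9, 44.5; 10.0: 39.8, 44.4
- north-west (time / min: target / %, substrate / %): 1.33: 47.1, 45.8; 4.00: 56.3, 31.0; 6.00: 54.2, 30.5; 10.0: 47.8, 33.2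

(readings scatter by 1 percentage point)
- removed target is counted in
- additions bring no volume worth counting
- a reading of substrate is of its free form alone
- Saturday's: at 15 min add substrate, 50.0% of the amount charged, then wait 5.0 min
- Sunday's: at 15 min add coupling partner, 100% of the amount charged, then wait 5.0 min
- Monday's: change nothing and wait 5.0 min more
- Friday's: at 15 min take out 90% of the target then present, then wait 5.0 min
- target, in percent of the substrate first charged, at 15 min
- which option adds most target ("none" when 2 percentage points or less is all one gets) (Saturday's / Sunday's / Monday's / Friday's / none)
- target present, with what was taken out counted in, in percent of the substrate first charged, after Saturday's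
- target present, with what was taken out counted in, in percent of the substrate first charged, after Monday's

The first way to the target at 15 min follows the west target alone, taking its fall as first order:

λ = 0.0309 min⁻¹, so target = 34.1%

The second way follows one molecule. Once a substrate molecule has left the free form, what is its chance of standing as target? This target share, a selectivity, is the target divided by the part of the charged substrate no longer free. The north-west flask, with [coupling partner] at 0.083 M, gives it without any west target reading:

share = 0.869 at 1.33 min, 0.716 at 10.0 min, falling at 0.0224 min⁻¹

Carried to 15 min, the chance is 0.640. Times the west flask's reacted 55.6%, that makes target = 35.6%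

The two ways part by 1.5 percentage points, and the first one is the likelier to cheat. At 4.00 min the west flask reads a share of 0.863 against 0.816 in the north-west flask, though at 10.0 min the two read 0.716 and 0.716. Its slope may therefore start from a high reading, though the two flasks also differ in [coupling partner], and this reckoning commits to 35.6%.

Waiting, by the same share, leaves 31.8%. The north-west flask reads free substrate at 30.5% at 6.00 min, lower than the west flask, so Sunday's may draw substrate down that far; at the early share, that gives an estimate of 43.9%. No run shows what Friday's or Saturday's flask makes afterwards, so this reckoning chooses Sunday's, the option with a reading behind it.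

The forecast gives 34% at 15 min, Friday's as the best option, 29.3% after Saturday's and 29.4% after Monday's: “With the catalyst dead, extra substrate or partner does nothing”.

The flask gives 36.1% at 15 min, and Sunday's adds most, 13 points; after Saturday's it holds 40.4%, after Monday's 32.1%.

    substrate + coupling partner ⇌ target (K = 49.0 M⁻¹, k = 0.170 M⁻¹ s⁻¹)
    substrate + coupling partner ⇌ isomer of the product (K = 600 M⁻¹, k = 0.0210 M⁻¹ s⁻¹)
    substrate + target → side product (k = 8.80 × 10⁻⁴ M⁻¹ s⁻¹)
    2 coupling partner → self-condensation product (k = 0.0130 M⁻¹ s⁻¹)

At 15.0 min, 19.5% stands as isomer of the product, and the flask's target share is 0.633. A neighbour flask with [coupling partner] at 0.033 M keeps 58% of its substrate free, so the carried share gives 26.9%; that neighbour holds 26.7% of target.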